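# Late double C8 hydroxylation route to the C4–O–C4 linked bis-flavan CNP0241481.1

Abbreviations in names: MOMO = methoxymethoxy (OCH2OCH3); TIPSO = triisopropylsilyloxy (OSi(i-Pr)3). Flavan numbering is used throughout (O1, C2, C3, C4; ring A = benzo ring; ring B = 2-aryl ring).

## The problem

The target is a dimeric flavan: two 2-(4-hydroxyphenyl)chroman-3-ol units, each with a 7,8-dihydroxylated ring A, are joined by an ether oxygen between their C4 atoms. Each pyran ring holds three contiguous stereocentres: one unit is (2R,3R,4R), all-cis, and the other is (2S,3R,4R), 2,3-trans-3,4-cis, so the units agree at C3 and C4 but are antipodal at C2 and cannot both come from one enantiomeric series of a 2-arylchroman. Within a unit the C2 aryl group can send reagents to the opposite face at C3 and C4, and a C3 substituent can steer C4; nothing in one unit controls the other except when the ether is made. That event is itself biased, because O-nucleophiles enter a flavan C4 cation pseudo-axially, trans to the C2 aryl group: this is the 2,4-trans relationship of the second unit but the opposite of the 2,4-cis relationship of the all-cis unit, whose C4–O bond must be set by other means. The molecule is fragile: two catechols that oxidise in air and base, a bridging ether that is benzylic on both sides and para to O7 in both rings (acid ionisation, hydrogenolysis), and benzylic C2–O1 bonds. The feature to exploit is that C8 of each ring A lies between O1 and the C7 oxygen. With O7 as a methoxymethyl ether this is the one doubly flanked, kinetically most acidic aryl position, so both C8 hydroxyls can be added last to a dimer built in the cheaper, less oxidation-prone 7-oxygenated series.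

## Retrosynthesis

**Unmasking (29 ⇒ 28 ⇒ 26).** Only O–Si and O–CH2OMe bonds are cut. The two aryl silyl ethers of 28 fall to buffered fluoride and the two aryl methoxymethyl ethers of 26 to a silyl triflate–bipyridyl complex. Hydrogenolysis or protic acid, the usual ways to free polyphenols, would attack the doubly benzylic bridge, and these groups avoid both. Each group also has a duty in the key step: the acetal directs, the bulky silyl ether does not. The forward steps must leave the bridge and the free catechols intact.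

**The two C8–O bonds (26 ⇒ 23).** Both C8–OH bonds are cut. The alternative of carrying 7,8-dioxygenated rings A from the start would need three differentiated ring A oxygens per unit. It would also turn every intermediate into an easily oxidised pyrogallol ether and blur the selectivity of the hydride-abstraction and cation steps below. Precursor 23 is the 8,8′-dideoxy dimer, in which each ring A is a resorcinol diether with a single doubly activated C–H. The forward step must lithiate twice at C8 in the presence of two free secondary alcohols, two benzylic ether C–H bonds and two aryl silyl ethers, then convert C–Li to C–O.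

**The bridge (23 ⇒ 22 ⇒ 17 + 21; 21 from 20).** The bridging oxygen is cut from C4 of the 2,3-trans unit. Cutting on the other side would require an O-nucleophile to enter C4 of the all-cis unit cis to its aryl group, against the pseudo-axial preference. On the chosen side the wanted 2,4-trans-3,4-cis arrangement is the preferred one. The all-cis unit therefore acts as the nucleophile, alcohol 17, which reacts through its O–H bond and keeps its C4 configuration. The trans unit acts as the electrophile, epoxide 21, made in the flask from chromene 20; it supplies the C3 hydroxyl, the C4 cation and both remaining stereocentres in one operation. An acetate on O3 of 17 leaves only O4 free; its removal from 22 gives 23. The forward step needs face selectivity at C4 of the cation and capture by a hindered secondary alcohol.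

**The all-cis unit (17 ⇒ 16 ⇒ 15 ⇒ 14 ⇒ 13 ⇒ 12 ⇒ 11 ⇒ 9).** Its three centres are disconnected as C–H bonds made by hydride on the face away from the aryl group. C4–H comes from ketone 16 (hydride anti to the axial acetoxy group) and C3–H from ketone 12 (bulky hydride anti to the aryl group). Oxygen reaches C4 by hydride abstraction (14 → 15) and C3 by hydroboration of chromene 9 (→ 11). Cation capture, osmylation and epoxidation can each place oxygen only trans to the aryl group, so two carbonyl reductions are the only disconnections whose known sense gives all-cis. The cost is seven steps from 9, each of a kind established on flavans.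

**Both C2 series from one racemate (9 ⇐ 7; 20 ⇐ 18; 7 and 18 ⇐ 6 ⇐ 2 + 4 ⇐ 1, 3).** The two units need opposite C2 configuration in equal amounts. Racemic flavanone 6 is therefore made once and divided. Asymmetric transfer hydrogenation with one enantiomer of the catalyst converts the (2S) half of one portion into cis-alcohol 7, and the mirror-image catalyst converts the (2R) half of a second portion into cis-alcohol 18. Each run leaves 6 enriched in the enantiomer that the other run consumes, so the leftovers are pooled and reused and neither antipode is waste. The C4 oxygen serves only as the resolution handle and as the leaving group toward chromenes 9 and 20. Flavanone 6 comes from acetophenone 2 and aldehyde 4 by condensation and oxa-Michael closure, and 2 and 4 from protection of commercial 1 and 3.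

## Roads not taken

**Alternative 1:** The C3=C4 bond of the 2,3-trans unit is traced back to an ester carbonyl. In ester A1 the C4 oxygen of the benzylated all-cis unit is acylated by a salicylic acid whose phenol oxygen carries a 1-arylallyl group. Cp2Ti(CH2)(Cl)AlMe2 methylenates the ester and the titanium alkylidene closes the ring onto the allyl group, giving 4-alkoxy-2H-chromene A2.
- Merits: the inter-unit C–O bond is made by acylation, so no C4 cation is involved and the coupling poses no facial question. The catechol oxygens are present from the start.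
- Weak points: A2 still lacks C3 and C4 of the trans unit. It needs H at C4 and OH at C3 added anti to each other, with the OH anti to the aryl group. Hydroboration adds syn and would give the 3,4-trans ether, and nothing in the substrate secures the face of hydride delivery to the ketal carbon in an epoxidation–reduction detour. The all-cis diol must be made anyway. The O-bound 1-arylallyl centre is prone to ionise under the Lewis-acidic Ti/Al reagent. The final hydrogenolysis of eight benzyl ethers must spare a doubly benzylic bridge.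
- Comparison: this road is better in that the coupling itself carries no stereochemical risk. The chosen plan sets against this that epoxide opening gives the ether and both remaining centres of the trans unit in one step with the known facial bias, and that its endgame is non-reductive.

**Alternative 2:** No skeletal bond is cut at the key stage. A3 is the ether of two identical all-cis units with a single free 4′-hydroxyl. Heated with base, the free phenol opens O1–C2 of its unit to a p-quinone methide and a ring A phenoxide, and reclosure gives the more stable 2,3-trans ring of A4.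
- Merits: a single chiral series suffices, and C2 epimerisation of flavan-3-ols through quinone methides is a known equilibrium.
- Weak points: A3 is itself hard to reach, because joining two all-cis units needs attack cis to the aryl group at C4 of one of them. The two ring B phenols must be differentiated. The ring-opened intermediate is a ring A phenoxide ortho to the carbon that carries the bridge, so it can expel the bridging alkoxide as an o-quinone methide and cleave the dimer. The end point is an equilibrium mixture of C2 epimers.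
- Comparison: this road is superior in needing one chiral building block instead of two. The chosen plan answers by making one racemate and using both antipodes.

**Alternative 3:** O1–C2, C3–C4 and the bridging C–O bond of the all-cis unit are made together. Salicylaldehyde A6 and the C4 alcohol A5 of the finished trans unit form a mixed acetal that ionises to an alkoxy o-quinone methide. [4+2] addition of (Z)-enol acetate A7 under a chiral phosphoric acid would give A8.
- Merits: it is the shortest access to the all-cis triad (Z geometry gives 2,3-cis, endo addition gives 2,4-cis), and the C4–O centre of A5 can come from reliable osmylation.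
- Weak points: the enol acetate must react through its acetoxy-bearing carbon as the nucleophilic terminus, against the normal polarisation of an enol ester. A5 is a benzylic alcohol that itself ionises under the acid required. Face selection must come from the catalyst in competition with the chiral alkoxy group. No close precedent exists for this combination.
- Comparison: if it worked it would replace the seven-step construction of 17 and is clearly better in step count. The chosen plan sets against this that each of the three centres is fixed by a reaction of established sense.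

Key step: step 17

## Route

Remark 1: racemic 6 is divided between steps 4 and 13, which are mirror-image kinetic resolutions. The unreduced 6 recovered from the two runs is enriched in opposite enantiomers; it is pooled to near-racemic 6 and reused.

Remark 2 (assumption): the (S,S)-configured catalyst is taken to reduce the (2S)-ketone and the (R,R)-configured catalyst the (2R)-ketone, by analogy with chroman-4-one reductions. If the sense is reversed, the two ligands change places between steps 4 and 13 and nothing else changes.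

Step 1
Reactants: 1 2′,4′-dihydroxyacetophenone
Product: 2 1-[2-hydroxy-4-(methoxymethoxy)phenyl]ethanone
Conditions: MOMCl (1.1 equiv), i-Pr2NEt, CH2Cl2, 0 °C → rt
Reagents that add atoms: chloromethyl methyl ether, COCCl
Why: Williamson-type O-alkylation; the 2′-hydroxyl is held in a hydrogen bond to the ketone and is much less nucleophilic, so only the 4′-oxygen is acetalised.

Step 2
Reactants: 3 4-hydroxybenzaldehyde
Product: 4 4-(triisopropylsilyloxy)benzaldehyde
Conditions: i-Pr3SiCl, imidazole, DMF, rt
Reagents that add atoms: triisopropylsilyl chloride, CC(C)[Si](Cl)(C(C)C)C(C)C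
Why: Imidazole-mediated silylation of a phenol; the bulky silyl group is installed now because it must later resist alkyllithium attack and must not direct metalation.

Step 3
Reactants: 2 1-[2-hydroxy-4-(methoxymethoxy)phenyl]ethanone; 4 4-(triisopropylsilyloxy)benzaldehyde
Product: 6 rac-7-MOMO-2-(4-TIPSO-phenyl)chroman-4-one, via chalcone 5 (not isolated)
Conditions: pyrrolidine (1 equiv), EtOH, 70 °C
Reagents that add atoms: none
Why: Amine-mediated Claisen–Schmidt condensation gives chalcone 5, whose 2′-phenol closes the pyranone by 6-endo-trig oxa-Michael addition. Hydroxide-free conditions spare the aryl silyl ether, and residual 5 is resubmitted; the product is racemic by design.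

Step 4
Reactants: 6 rac-7-MOMO-2-(4-TIPSO-phenyl)chroman-4-one (first portion)
Product: 7 (2S,4S)-7-MOMO-2-(4-TIPSO-phenyl)chroman-4-ol
Conditions: Cp*RhCl[(S,S)-TsDPEN] (1 mol %), HCO2H/Et3N (5:2), EtOAc, rt, stopped near half conversion
Reagents that add atoms: none
Why: Asymmetric transfer hydrogenation used as a kinetic resolution of a racemic flavanone (metal–ligand bifunctional hydride transfer). The catalyst should reduce the (2S)-ketone fast, hydride entering C4 trans to the C2 aryl group, so 7 is the 2,4-cis alcohol with C4 set by the catalyst. The slow (2R) enantiomer of 6 stays as ketone and is removed by chromatography.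

Step 5
Reactants: 7 (2S,4S)-7-MOMO-2-(4-TIPSO-phenyl)chroman-4-ol
Product: 9 (2S)-7-MOMO-2-(4-TIPSO-phenyl)-2H-chromene, via 4-mesylate 8 (not isolated)
Conditions: MsCl, Et3N (4 equiv), CH2Cl2, 0 °C → rt, dark
Reagents that add atoms: none
Why: Sulfonylation of the p-alkoxybenzylic alcohol and amine-induced E1-type loss of methanesulfonate toward C3 give the conjugated 2H-chromene. C2 is not involved, and base rather than acid avoids cationic dimerisation of the electron-rich alkene.

Step 6
Reactants: 9 (2S)-7-MOMO-2-(4-TIPSO-phenyl)-2H-chromene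
Product: 11 (2R,3S)-7-MOMO-2-(4-TIPSO-phenyl)chroman-3-ol, via 3-boryl adduct 10 (not isolated)
Conditions: BH3·THF, THF, 0 °C → rt; then H2O, 30% H2O2, pH 7 NaH2PO4/Na2HPO4 buffer, 0 °C → rt
Reagents that add atoms: hydrogen peroxide, OO
Why: Hydroboration–oxidation of a flav-3-ene: boron adds to C3, the β-carbon of the electron-rich styrene, from the face anti to the C2 aryl group. Boron-to-oxygen migration occurs with retention, giving the 2,3-trans alcohol (3S); neutral peroxide protects the aryl silyl ether.

Step 7
Reactants: 11 (2R,3S)-7-MOMO-2-(4-TIPSO-phenyl)chroman-3-ol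
Product: 12 (2R)-7-MOMO-2-(4-TIPSO-phenyl)chroman-3-one
Conditions: Dess–Martin periodinane, NaHCO3, CH2Cl2, 0 °C → rt; used crude
Reagents that add atoms: none
Why: Dess–Martin oxidation under buffered, non-enolising conditions; the ketone is used at once because C2 is now α to a carbonyl.

Step 8
Reactants: 12 (2R)-7-MOMO-2-(4-TIPSO-phenyl)chroman-3-one
Product: 13 (2R,3R)-7-MOMO-2-(4-TIPSO-phenyl)chroman-3-ol
Conditions: LiBH(s-Bu)3, THF, −78 °C; then H2O
Reagents that add atoms: none
Why: The bulky hydride attacks the C3 carbonyl from the face opposite the C2 aryl group, the established way to 2,3-cis-flavan-3-ols; C3 becomes R.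

Step 9
Reactants: 13 (2R,3R)-7-MOMO-2-(4-TIPSO-phenyl)chroman-3-ol
Product: 14 (2R,3R)-7-MOMO-2-(4-TIPSO-phenyl)chroman-3-yl acetate
Conditions: Ac2O, pyridine, DMAP (cat.), CH2Cl2, rt
Reagents that add atoms: acetic anhydride, CC(=O)OC(C)=O
Why: DMAP-catalysed acylation; the acetate blocks O3 for the later etherification, prevents self-condensation in step 10 and inductively tempers ionisation at C4.

Step 10
Reactants: 14 (2R,3R)-7-MOMO-2-(4-TIPSO-phenyl)chroman-3-yl acetate
Product: 15 (2R,3R,4S)-4-hydroxy-7-MOMO-2-(4-TIPSO-phenyl)chroman-3-yl acetate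
Conditions: DDQ (1.5 equiv), CH2Cl2/H2O (18:1), 0 °C → rt
Reagents that add atoms: water, O
Why: Benzylic oxidation by hydride abstraction: DDQ removes the pseudo-axial C4 hydride to give a cation stabilised by the para O7 and ortho O1, which water captures. Attack trans to the aryl group (4S) is expected, but either epimer serves because step 11 removes this centre.

Step 11
Reactants: 15 (2R,3R,4S)-4-hydroxy-7-MOMO-2-(4-TIPSO-phenyl)chroman-3-yl acetate
Product: 16 (2R,3S)-7-MOMO-4-oxo-2-(4-TIPSO-phenyl)chroman-3-yl acetate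
Conditions: Dess–Martin periodinane, NaHCO3, CH2Cl2, 0 °C → rt
Reagents that add atoms: none
Why: Dess–Martin oxidation of a benzylic secondary alcohol; buffered conditions avoid epimerisation at C3 of the 2,3-cis acyloxy ketone.

Step 12
Reactants: 16 (2R,3S)-7-MOMO-4-oxo-2-(4-TIPSO-phenyl)chroman-3-yl acetate
Product: 17 (2R,3R,4R)-4-hydroxy-7-MOMO-2-(4-TIPSO-phenyl)chroman-3-yl acetate
Conditions: NaBH4, CeCl3·7H2O, MeOH/THF, −78 → −40 °C; AcOH quench
Reagents that add atoms: none
Why: Luche reduction: hydride enters C4 pseudo-axially, anti to the pseudo-axial C3 acetoxy group (Felkin–Anh polar model) and trans to the aryl group, giving the equatorial hydroxyl cis to both neighbours (4R). This is the sense known for borohydride reduction of 2,3-cis-dihydroflavonols; low temperature and the cerium salt suppress acetyl migration and C3 epimerisation.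

Step 13
Reactants: 6 rac-7-MOMO-2-(4-TIPSO-phenyl)chroman-4-one (second portion)
Product: 18 (2R,4R)-7-MOMO-2-(4-TIPSO-phenyl)chroman-4-ol
Conditions: Cp*RhCl[(R,R)-TsDPEN] (1 mol %), HCO2H/Et3N (5:2), EtOAc, rt, stopped near half conversion
Reagents that add atoms: none
Why: The mirror image of step 4: the (R,R)-catalyst should reduce the (2R)-ketone fast by the same bifunctional hydride transfer, again trans to the C2 aryl group, giving the 2,4-cis alcohol of the antipodal series. The C4 centre is lost in step 14, so only the C2 purity of 18 matters; the slow (2S) enantiomer of 6 stays as ketone and is removed by chromatography.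

Step 14
Reactants: 18 (2R,4R)-7-MOMO-2-(4-TIPSO-phenyl)chroman-4-ol
Product: 20 (2R)-7-MOMO-2-(4-TIPSO-phenyl)-2H-chromene, via 4-mesylate 19 (not isolated)
Conditions: MsCl, Et3N (4 equiv), CH2Cl2, 0 °C → rt, dark
Reagents that add atoms: none
Why: The same sulfonylation–elimination as in step 5, in the antipodal series.

Step 15
Reactants: 20 (2R)-7-MOMO-2-(4-TIPSO-phenyl)-2H-chromene; 17 (2R,3R,4R)-4-hydroxy-7-MOMO-2-(4-TIPSO-phenyl)chroman-3-yl acetate
Product: 22 (2R,3R,4R)-4-{[(2S,3R,4R)-3-hydroxy-7-MOMO-2-(4-TIPSO-phenyl)chroman-4-yl]oxy}-7-MOMO-2-(4-TIPSO-phenyl)chroman-3-yl acetate, via epoxide 21 (not isolated)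
Conditions: dimethyldioxirane (acetone solution, 1.1 equiv), CH2Cl2, −40 °C, volatiles removed cold; then 17, ZnCl2 (1 equiv), 4 Å MS, THF, −78 → 0 °C
Reagents that add atoms: dimethyldioxirane, CC1(C)OO1
Why: Epoxidation occurs anti to the C2 aryl group. ZnCl2 then opens the oxirane at C4, where the cation is stabilised by O7 and O1, and the C4 hydroxyl of 17 adds pseudo-axially, trans to the aryl group and on the face of the departing oxygen, to give the 3,4-cis (4R) ether (Lewis acid alcoholysis of a benzylic epoxide, same facial sense as alcohol capture of 2,3-trans-flavan-4-yl cations). C4 of 17 reacts through its O–H bond and keeps its configuration; its acetate blocks O3 and disfavours ionisation of the acceptor.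

Step 16
Reactants: 22 (the 3-acetate of the coupled ether)
Product: 23 (2R,3R,4R)-4-{[(2S,3R,4R)-3-hydroxy-7-MOMO-2-(4-TIPSO-phenyl)chroman-4-yl]oxy}-7-MOMO-2-(4-TIPSO-phenyl)chroman-3-ol
Conditions: i-Bu2AlH (4 equiv), CH2Cl2, −78 °C; aq potassium sodium tartrate
Reagents that add atoms: none
Why: Reductive removal of the acetate at low temperature leaves the acetals, the aryl silyl ethers and the bridging ether untouched and frees both C3 hydroxyls for the metalation.

Step 17
Reactants: 23 (8,8′-dideoxy bis-flavan ether, 7-O-MOM, 4′-O-TIPS, both C3 hydroxyls free)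
Product: 26 (2R,3R,4R)-4-{[(2S,3R,4R)-3,8-dihydroxy-7-MOMO-2-(4-TIPSO-phenyl)chroman-4-yl]oxy}-7-MOMO-2-(4-TIPSO-phenyl)chroman-3,8-diol, via tetralithio species 24 (not isolated), via bis-boronate 25 (not isolated)
Conditions: s-BuLi (5.5 equiv), TMEDA, THF, −78 °C; B(OMe)3, −78 °C → rt; AcOH, 30% H2O2, 0 °C → rt
Reagents that add atoms: hydrogen peroxide, OO
Why: The first two equivalents of s-BuLi convert both C3 hydroxyls into lithium alkoxides; these remain as spectators and make removal of the neighbouring C2 and C4 hydrogens, and with it β-elimination or [1,2]-Wittig shift of the bridge, electrostatically unfavourable. A further equivalent per unit, held by the methoxymethyl oxygens and O1 (complex-induced proximity), removes H8, the only ring A hydrogen flanked by two oxygen substituents. The aryllithium adds to B(OMe)3 to give boronate 25; peroxide adds to boron and the aryl group migrates from boron to oxygen with retention at carbon, hydrolysis giving the C8 phenol. The closest known reaction type is directed ortho-metalation of 1,3-dioxygenated arenes and 7-alkoxychromans followed by borylation–oxidation. No ring is closed and no stereocentre is created; the six existing centres are remote from the carbanionic sites and are not epimerised. The step needs C8 over C6, ring B and the benzylic positions, twice: C6 has only one ortho oxygen, and the ring B ortho positions lie next to bulky, non-coordinating triisopropylsilyl ethers, which also resist attack of the alkyllithium at silicon. Oxidation is run weakly acidic so that neither the aryl silyl ethers nor the new electron-rich phenols meet alkaline peroxide.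

Step 18
Reactants: 26 (8,8′-diol with 7-O-MOM and 4′-O-TIPS)
Product: 28 (2R,3R,4R)-4-{[(2S,3R,4R)-3,7,8-trihydroxy-2-(4-TIPSO-phenyl)chroman-4-yl]oxy}-2-(4-TIPSO-phenyl)chroman-3,7,8-triol, via hexakis-TMS ether 27 (not isolated)
Conditions: Me3SiOTf, 2,2′-bipyridyl, CH2Cl2, 0 °C → rt; then H2O/MeOH
Reagents that add atoms: none
Why: The silyl triflate–bipyridyl complex converts aryl methoxymethyl ethers into aryl trimethylsilyl ethers (the CH2OMe unit passes to the pyridine nitrogen) without free acid, so the ionisable C4–O–C4 ether should survive. Free hydroxyls are silylated in passing and all Me3Si–O bonds are hydrolysed on work-up.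

Step 19
Reactants: 28 (4′,4′-bis-O-TIPS hexaol)
Product: 29 (2R,3R,4R)-4-{[(2S,3R,4R)-3,7,8-trihydroxy-2-(4-hydroxyphenyl)chroman-4-yl]oxy}-2-(4-hydroxyphenyl)chroman-3,7,8-triol
Conditions: Bu4NF, AcOH (1:1), THF, 0 °C, argon
Reagents that add atoms: none
Why: Fluoride cleaves the two aryl silyl ethers; acetic acid buffering and exclusion of air keep the catechols from phenoxide-mediated oxidation.

## Compound list

1 | 2′,4′-dihydroxyacetophenone | CC(=O)c1ccc(O)cc1O | starting material
2 | 1-[2-hydroxy-4-(methoxymethoxy)phenyl]ethanone | CC(=O)c1ccc(OCOC)cc1O | intermediate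
3 | 4-hydroxybenzaldehyde | O=Cc1ccc(O)cc1 | starting material
4 | 4-(triisopropylsilyloxy)benzaldehyde | O=Cc1ccc(O[Si](C(C)C)(C(C)C)C(C)C)cc1 | intermediate
5 | (E)-1-[2-hydroxy-4-(methoxymethoxy)phenyl]-3-[4-(triisopropylsilyloxy)phenyl]prop-2-en-1-one | O=C(/C=C/c1ccc(O[Si](C(C)C)(C(C)C)C(C)C)cc1)c1ccc(OCOC)cc1O | intermediate (not isolated)
6 | rac-7-MOMO-2-(4-TIPSO-phenyl)chroman-4-one | O=C1CC(c2ccc(O[Si](C(C)C)(C(C)C)C(C)C)cc2)Oc2cc(OCOC)ccc21 | intermediate
7 | (2S,4S)-7-MOMO-2-(4-TIPSO-phenyl)chroman-4-ol (2,4-cis) | O[C@H]1C[C@@H](c2ccc(O[Si](C(C)C)(C(C)C)C(C)C)cc2)Oc2cc(OCOC)ccc21 | intermediate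
8 | methanesulfonate of 7 | CS(=O)(=O)O[C@H]1C[C@@H](c2ccc(O[Si](C(C)C)(C(C)C)C(C)C)cc2)Oc2cc(OCOC)ccc21 | intermediate (not isolated)
9 | (2S)-7-MOMO-2-(4-TIPSO-phenyl)-2H-chromene | C1=C[C@@H](c2ccc(O[Si](C(C)C)(C(C)C)C(C)C)cc2)Oc2cc(OCOC)ccc12 | intermediate
10 | 3-boryl adduct of 9 (BH2 on C3, trans to the C2 aryl group) | B[C@H]1Cc2ccc(OCOC)cc2O[C@@H]1c1ccc(O[Si](C(C)C)(C(C)C)C(C)C)cc1 | intermediate (not isolated)
11 | (2R,3S)-7-MOMO-2-(4-TIPSO-phenyl)chroman-3-ol (2,3-trans) | O[C@H]1Cc2ccc(OCOC)cc2O[C@@H]1c1ccc(O[Si](C(C)C)(C(C)C)C(C)C)cc1 | intermediate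
12 | (2R)-7-MOMO-2-(4-TIPSO-phenyl)chroman-3-one | O=C1Cc2ccc(OCOC)cc2O[C@@H]1c1ccc(O[Si](C(C)C)(C(C)C)C(C)C)cc1 | intermediate
13 | (2R,3R)-7-MOMO-2-(4-TIPSO-phenyl)chroman-3-ol (2,3-cis) | O[C@@H]1Cc2ccc(OCOC)cc2O[C@@H]1c1ccc(O[Si](C(C)C)(C(C)C)C(C)C)cc1 | intermediate
14 | (2R,3R)-7-MOMO-2-(4-TIPSO-phenyl)chroman-3-yl acetate | CC(=O)O[C@@H]1Cc2ccc(OCOC)cc2O[C@@H]1c1ccc(O[Si](C(C)C)(C(C)C)C(C)C)cc1 | intermediate
15 | (2R,3R,4S)-4-hydroxy-7-MOMO-2-(4-TIPSO-phenyl)chroman-3-yl acetate (2,3-cis-3,4-trans) | CC(=O)O[C@@H]1[C@@H](O)c2ccc(OCOC)cc2O[C@@H]1c1ccc(O[Si](C(C)C)(C(C)C)C(C)C)cc1 | intermediate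
16 | (2R,3S)-7-MOMO-4-oxo-2-(4-TIPSO-phenyl)chroman-3-yl acetate (2,3-cis) | CC(=O)O[C@@H]1C(=O)c2ccc(OCOC)cc2O[C@@H]1c1ccc(O[Si](C(C)C)(C(C)C)C(C)C)cc1 | intermediate
17 | (2R,3R,4R)-4-hydroxy-7-MOMO-2-(4-TIPSO-phenyl)chroman-3-yl acetate (all-cis) | CC(=O)O[C@@H]1[C@H](O)c2ccc(OCOC)cc2O[C@@H]1c1ccc(O[Si](C(C)C)(C(C)C)C(C)C)cc1 | intermediate
18 | (2R,4R)-7-MOMO-2-(4-TIPSO-phenyl)chroman-4-ol (2,4-cis) | O[C@@H]1C[C@H](c2ccc(O[Si](C(C)C)(C(C)C)C(C)C)cc2)Oc2cc(OCOC)ccc21 | intermediate
19 | methanesulfonate of 18 | CS(=O)(=O)O[C@@H]1C[C@H](c2ccc(O[Si](C(C)C)(C(C)C)C(C)C)cc2)Oc2cc(OCOC)ccc21 | intermediate (not isolated)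
20 | (2R)-7-MOMO-2-(4-TIPSO-phenyl)-2H-chromene | C1=C[C@H](c2ccc(O[Si](C(C)C)(C(C)C)C(C)C)cc2)Oc2cc(OCOC)ccc12 | intermediate
21 | (2S,3R,4R)-3,4-epoxy-7-MOMO-2-(4-TIPSO-phenyl)chromane (oxirane trans to the aryl group) | [C@@H]1(c3ccc(O[Si](C(C)C)(C(C)C)C(C)C)cc3)Oc2cc(OCOC)ccc2[C@H]2O[C@@H]12 | intermediate (not isolated)
22 | (2R,3R,4R)-4-{[(2S,3R,4R)-3-hydroxy-7-MOMO-2-(4-TIPSO-phenyl)chroman-4-yl]oxy}-7-MOMO-2-(4-TIPSO-phenyl)chroman-3-yl acetate | c1(O[Si](C(C)C)(C(C)C)C(C)C)ccc([C@H]2Oc3c(ccc(OCOC)c3)[C@@H](O[C@@H]3c4ccc(OCOC)cc4O[C@@H](c4ccc(O[Si](C(C)C)(C(C)C)C(C)C)cc4)[C@@H]3O)[C@H]2OC(C)=O)cc1 | intermediate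
23 | (2R,3R,4R)-4-{[(2S,3R,4R)-3-hydroxy-7-MOMO-2-(4-TIPSO-phenyl)chroman-4-yl]oxy}-7-MOMO-2-(4-TIPSO-phenyl)chroman-3-ol | c1(O[Si](C(C)C)(C(C)C)C(C)C)ccc([C@H]2Oc3c(ccc(OCOC)c3)[C@@H](O[C@@H]3c4ccc(OCOC)cc4O[C@@H](c4ccc(O[Si](C(C)C)(C(C)C)C(C)C)cc4)[C@@H]3O)[C@H]2O)cc1 | intermediate
24 | 8,8′-dilithio derivative of 23 as its 3,3′-dilithium dialkoxide | c1(O[Si](C(C)C)(C(C)C)C(C)C)ccc([C@H]2Oc3c(ccc(OCOC)c3[Li])[C@@H](O[C@@H]3c4ccc(OCOC)c([Li])c4O[C@@H](c4ccc(O[Si](C(C)C)(C(C)C)C(C)C)cc4)[C@@H]3O[Li])[C@H]2O[Li])cc1 | intermediate (not isolated)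
25 | 8,8′-bis(dimethoxyboryl) derivative of 23 | c1(O[Si](C(C)C)(C(C)C)C(C)C)ccc([C@H]2Oc3c(ccc(OCOC)c3B(OC)OC)[C@@H](O[C@@H]3c4ccc(OCOC)c(B(OC)OC)c4O[C@@H](c4ccc(O[Si](C(C)C)(C(C)C)C(C)C)cc4)[C@@H]3O)[C@H]2O)cc1 | intermediate (not isolated)
26 | (2R,3R,4R)-4-{[(2S,3R,4R)-3,8-dihydroxy-7-MOMO-2-(4-TIPSO-phenyl)chroman-4-yl]oxy}-7-MOMO-2-(4-TIPSO-phenyl)chroman-3,8-diol | c1(O[Si](C(C)C)(C(C)C)C(C)C)ccc([C@H]2Oc3c(ccc(OCOC)c3O)[C@@H](O[C@@H]3c4ccc(OCOC)c(O)c4O[C@@H](c4ccc(O[Si](C(C)C)(C(C)C)C(C)C)cc4)[C@@H]3O)[C@H]2O)cc1 | intermediate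
27 | 3,3′,7,7′,8,8′-hexakis-O-(trimethylsilyl) ether of 28 | c1(O[Si](C(C)C)(C(C)C)C(C)C)ccc([C@H]2Oc3c(ccc(O[Si](C)(C)C)c3O[Si](C)(C)C)[C@@H](O[C@@H]3c4ccc(O[Si](C)(C)C)c(O[Si](C)(C)C)c4O[C@@H](c4ccc(O[Si](C(C)C)(C(C)C)C(C)C)cc4)[C@@H]3O[Si](C)(C)C)[C@H]2O[Si](C)(C)C)cc1 | intermediate (not isolated)
28 | (2R,3R,4R)-4-{[(2S,3R,4R)-3,7,8-trihydroxy-2-(4-TIPSO-phenyl)chroman-4-yl]oxy}-2-(4-TIPSO-phenyl)chroman-3,7,8-triol | c1(O[Si](C(C)C)(C(C)C)C(C)C)ccc([C@H]2Oc3c(ccc(O)c3O)[C@@H](O[C@@H]3c4ccc(O)c(O)c4O[C@@H](c4ccc(O[Si](C(C)C)(C(C)C)C(C)C)cc4)[C@@H]3O)[C@H]2O)cc1 | intermediate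
29 | (2R,3R,4R)-4-{[(2S,3R,4R)-3,7,8-trihydroxy-2-(4-hydroxyphenyl)chroman-4-yl]oxy}-2-(4-hydroxyphenyl)chroman-3,7,8-triol | Oc1ccc([C@H]2Oc3c(ccc(O)c3O)[C@@H](O[C@@H]3c4ccc(O)c(O)c4O[C@@H](c4ccc(O)cc4)[C@@H]3O)[C@H]2O)cc1 | target

## Step count and least certain steps

Total: 19 steps. Longest linear sequence: 16 steps (1, 3–12, 15–19); step 2 and steps 13–14 are the side branches. Because two separately resolved partners are joined in step 15, residual minor enantiomers end up in diastereomeric ethers that chromatography should remove.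

**Step 17 (key step).** Most likely to go wrong is an incomplete second metalation: the dilithium dialkoxide can form poorly soluble mixed aggregates with s-BuLi at −78 °C, and if the reaction is then forced, slow removal of the benzylic C4 hydrogens next to the bridging oxygen (followed by [1,2]-Wittig shift or β-elimination) gains ground. The fallback sets out from 23 and returns at 29. It replaces the lithium alkoxides by silyl ethers, so that only two deprotonations are needed and the substrate stays in solution. t-BuMe2SiCl and imidazole in DMF give the bis-silyl ether F1. s-BuLi/TMEDA (2.5 equiv), B(OMe)3 and AcOH/H2O2 give the 8,8′-diol F2. Me3SiOTf/2,2′-bipyridyl and water give the tetraphenol F3. Bu4NF/AcOH then removes all four silyl groups to give 29.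

**Step 15.** Most likely to go wrong is Lewis acid-induced rearrangement of the oxirane to the flavan-3-one (hydride shift), or attack of the new C3 hydroxyl of 22 on a second epoxide outrunning the hindered acceptor. Facial selectivity at C4 may also erode if the alcohol approaches anti to the C3 oxygen. The fallback sets out from 20 and returns at 22. Hydroboration–oxidation of 20 under the conditions of step 6 gives the (2S,3R)-flavan-3-ol F4. DDQ in CH2Cl2 with excess 17 and 4 Å molecular sieves then generates the same C4 cation by hydride abstraction as a tight ion pair, and 17 captures it (the known C4 alkoxylation of flavan-3-ols), giving 22; unreacted 17 is recovered.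

**Step 12.** Most likely to go wrong is migration of the acetyl group from the axial O3 to the new equatorial O4 in the basic borohydride medium, or epimerisation at C3 before the ketone is reduced. The fallback sets out from 13 and returns at 17. It keeps O3 free and places the acetate last under stereoelectronic control. DDQ in wet CH2Cl2 converts 13 into the 3,4-diol F5. MnO2 oxidises only the benzylic hydroxyl to the 2,3-cis-dihydroflavonol F6. NaBH4/CeCl3·7H2O gives the all-cis diol F7. MeC(OMe)3 with catalytic camphorsulfonic acid gives the cyclic orthoester F8, whose hydrolysis in aqueous acetic acid opens to the axial ester and equatorial alcohol, that is 17.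

**Step 18.** Most likely to go wrong is ionisation of a C4–O bond of the bridge once the para oxygen is unmasked in the presence of the silyl triflate, together with incomplete acetal cleavage. The fallback sets out from 26 and returns at 28. It disarms the bridge before deprotection. Ac2O, pyridine and DMAP give the tetraacetate F9; acyl groups on O3 and O8 of both units lower the donor power of ring A and destabilise the C4 cations. Me3SiOTf/2,2′-bipyridyl and water give the 7,7′-diphenol F10. Catalytic K2CO3 in MeOH under argon at 0 °C removes the four acetates and returns 28; partial loss of aryl silyl ether at this point is harmless because step 19 follows.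

## Further compounds

F1 | step 17 | 3,3′-bis-O-(tert-butyldimethylsilyl) ether of 23 | c1(O[Si](C(C)C)(C(C)C)C(C)C)ccc([C@H]2Oc3c(ccc(OCOC)c3)[C@@H](O[C@@H]3c4ccc(OCOC)cc4O[C@@H](c4ccc(O[Si](C(C)C)(C(C)C)C(C)C)cc4)[C@@H]3O[Si](C)(C)C(C)(C)C)[C@H]2O[Si](C)(C)C(C)(C)C)cc1
F2 | step 17 | 3,3′-bis-O-(tert-butyldimethylsilyl) ether of 26 (8,8′-diol) | c1(O[Si](C(C)C)(C(C)C)C(C)C)ccc([C@H]2Oc3c(ccc(OCOC)c3O)[C@@H](O[C@@H]3c4ccc(OCOC)c(O)c4O[C@@H](c4ccc(O[Si](C(C)C)(C(C)C)C(C)C)cc4)[C@@H]3O[Si](C)(C)C(C)(C)C)[C@H]2O[Si](C)(C)C(C)(C)C)cc1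
F3 | step 17 | 3,3′-bis-O-(tert-butyldimethylsilyl) ether of 28 (7,7′,8,8′-tetraphenol) | c1(O[Si](C(C)C)(C(C)C)C(C)C)ccc([C@H]2Oc3c(ccc(O)c3O)[C@@H](O[C@@H]3c4ccc(O)c(O)c4O[C@@H](c4ccc(O[Si](C(C)C)(C(C)C)C(C)C)cc4)[C@@H]3O[Si](C)(C)C(C)(C)C)[C@H]2O[Si](C)(C)C(C)(C)C)cc1
F4 | step 15 | (2S,3R)-7-MOMO-2-(4-TIPSO-phenyl)chroman-3-ol (2,3-trans) | O[C@@H]1Cc2ccc(OCOC)cc2O[C@H]1c1ccc(O[Si](C(C)C)(C(C)C)C(C)C)cc1
F5 | step 12 | (2R,3R,4S)-7-MOMO-2-(4-TIPSO-phenyl)chroman-3,4-diol (2,3-cis-3,4-trans) | O[C@@H]1[C@@H](O)c2ccc(OCOC)cc2O[C@@H]1c1ccc(O[Si](C(C)C)(C(C)C)C(C)C)cc1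
F6 | step 12 | (2R,3S)-3-hydroxy-7-MOMO-2-(4-TIPSO-phenyl)chroman-4-one (2,3-cis) | O[C@@H]1C(=O)c2ccc(OCOC)cc2O[C@@H]1c1ccc(O[Si](C(C)C)(C(C)C)C(C)C)cc1
F7 | step 12 | (2R,3R,4R)-7-MOMO-2-(4-TIPSO-phenyl)chroman-3,4-diol (all-cis) | O[C@@H]1[C@H](O)c2ccc(OCOC)cc2O[C@@H]1c1ccc(O[Si](C(C)C)(C(C)C)C(C)C)cc1
F8 | step 12 | cyclic 3,4-O-(1-methoxyethylidene) orthoester of F7 | COC1(C)O[C@@H]2[C@H](O1)c1ccc(OCOC)cc1O[C@@H]2c1ccc(O[Si](C(C)C)(C(C)C)C(C)C)cc1
F9 | step 18 | 3,3′,8,8′-tetra-O-acetate of 26 | c1(O[Si](C(C)C)(C(C)C)C(C)C)ccc([C@H]2Oc3c(ccc(OCOC)c3OC(C)=O)[C@@H](O[C@@H]3c4ccc(OCOC)c(OC(C)=O)c4O[C@@H](c4ccc(O[Si](C(C)C)(C(C)C)C(C)C)cc4)[C@@H]3OC(C)=O)[C@H]2OC(C)=O)cc1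
F10 | step 18 | 3,3′,8,8′-tetra-O-acetate of 28 (7,7′-diphenol) | c1(O[Si](C(C)C)(C(C)C)C(C)C)ccc([C@H]2Oc3c(ccc(O)c3OC(C)=O)[C@@H](O[C@@H]3c4ccc(O)c(OC(C)=O)c4O[C@@H](c4ccc(O[Si](C(C)C)(C(C)C)C(C)C)cc4)[C@@H]3OC(C)=O)[C@H]2OC(C)=O)cc1
A1 | alternative 1 | ester of the C4 hydroxyl of the benzylated all-cis unit with 3,4-bis(benzyloxy)-2-[1-(4-benzyloxyphenyl)allyloxy]benzoic acid | O=C(O[C@@H]2c3ccc(OCc9ccccc9)c(OCc9ccccc9)c3O[C@H](c3ccc(OCc9ccccc9)cc3)[C@@H]2OCc9ccccc9)c1ccc(OCc9ccccc9)c(OCc9ccccc9)c1O[C@H](C=C)c1ccc(OCc9ccccc9)cc1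
A2 | alternative 1 | 4-alkoxy-2-aryl-2H-chromene enol ether of the benzylated all-cis unit | C1(O[C@@H]2c3ccc(OCc9ccccc9)c(OCc9ccccc9)c3O[C@H](c3ccc(OCc9ccccc9)cc3)[C@@H]2OCc9ccccc9)=C[C@H](c2ccc(OCc9ccccc9)cc2)Oc2c(OCc9ccccc9)c(OCc9ccccc9)ccc12
A3 | alternative 2 | benzylated C4–O–C4 ether of two all-cis units with one free 4′-hydroxyl | c1(OCc9ccccc9)ccc([C@H]2Oc3c(ccc(OCc9ccccc9)c3OCc9ccccc9)[C@@H](O[C@@H]3c4ccc(OCc9ccccc9)c(OCc9ccccc9)c4O[C@H](c4ccc(O)cc4)[C@@H]3OCc9ccccc9)[C@H]2OCc9ccccc9)cc1
A4 | alternative 2 | benzylated target with one free 4′-hydroxyl | c1(OCc9ccccc9)ccc([C@H]2Oc3c(ccc(OCc9ccccc9)c3OCc9ccccc9)[C@@H](O[C@@H]3c4ccc(OCc9ccccc9)c(OCc9ccccc9)c4O[C@@H](c4ccc(O)cc4)[C@@H]3OCc9ccccc9)[C@H]2OCc9ccccc9)cc1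
A5 | alternative 3 | benzylated 2,3-trans-3,4-cis unit with free C4 hydroxyl | O[C@@H]1c2ccc(OCc3ccccc3)c(OCc3ccccc3)c2O[C@@H](c2ccc(OCc3ccccc3)cc2)[C@@H]1OCc1ccccc1
A6 | alternative 3 | 3,4-bis(benzyloxy)-2-hydroxybenzaldehyde | O=Cc1ccc(OCc2ccccc2)c(OCc2ccccc2)c1O
A7 | alternative 3 | (Z)-2-[4-(benzyloxy)phenyl]ethenyl acetate | CC(=O)O/C=C\c1ccc(OCc2ccccc2)cc1
A8 | alternative 3 | benzylated target with C3 acetate on the all-cis unit | c1(OCc9ccccc9)ccc([C@H]2Oc3c(ccc(OCc9ccccc9)c3OCc9ccccc9)[C@@H](O[C@@H]3c4ccc(OCc9ccccc9)c(OCc9ccccc9)c4O[C@@H](c4ccc(OCc9ccccc9)cc4)[C@@H]3OCc9ccccc9)[C@H]2OC(C)=O)cc1
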